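The runs were generated by integration with constants of no real substance; scatter was added.

Slowness marks the loss of J in both earlier runs, and the flask asked about lies between them in charge.

| setting | green | violet | flask |
|---|---|---|---|
| D | 0.050 M (fed, over 12 h) | 0.20 M (fed, over 12 h) | 0.10 M (fed, over 12 h) |
| Q | 40 mM (held) | 40 mM (held) | 40 mM (held) |
| remark | run made earlier | run made earlier |  |
| time |  |  | 40 h |

- green (time / h: J / %, D / %): 4.00: 12.0, 8.4; 6.00: 19.8, 8.6; 8.00: 27.9, 8.3; 12.0: 43.9, 8.2; 20.0: 32.2, 0; 30.0: 6.9, 0.3; 50.0: 0, 0
- violet (time / h: J / %, D / %): 4.00: 14.1, 13.0; 6.00: 25.4, 16.5; 8.00: 38.1, 18.1; 12.0: 64.0, 20.7; 20.0: 78.2, 0; 30.0: 72.5, 0; 50.0: 59.5, 0.4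

(readings scatter by 0.5 percentage points)

- the analysis behind the earlier runs scatters by 0.5 percentage points, standard deviation
- at the start none of Q is in solution
- a reading or a percentage of J counts all its forms, free or not
- percentages count the whole charge, also what has not yet gone in

* time up to 40 h at which J stands highest
* the amount of J, in percent of the D charged, at that time

With D reading 0 % at 20.0 h, the violet run loses J at 1.25 mM h⁻¹ up to 50.0 h. The green run, from 20.0 h to 30.0 h, loses 1.27 mM h⁻¹, nearly the same, though the violet run holds ten times the J. This flat, zero-order loss, the toll, is the millimoles of J per litre lost each hour once D reads near zero, as read over these two stretches.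

During the feed, a similar freezing gives two extreme flasks. By 12 h the green run has lost 23.9 mM to neither J nor D, and the violet run 30.6 mM. Paying the green loss, this flask holds 76.0 % as J plus D at the end of the feed; paying the violet loss, 69.4 %. This reckoning puts the flask between them, its charge standing above the green run's and below the violet run's. Remaining D then turns into J while the toll runs, so J should peak shortly after the feed, some points under that band. The forecast, calling the late loss “nearly zero order”, gives 67 % at 14.5 h, just below the band.

The flask reaches 64.4 % at 14.6 h, by this scheme: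

    D + G → J (k = 0.621 M⁻¹ min⁻¹)
    G + J → L (k = 0.855 M⁻¹ min⁻¹)
    G + L → X (k = 0.366 M⁻¹ min⁻¹)
    E ⇌ J, rate k4*(cs4 - [J]) while solid is left; crystals form when [J] > cs4 (solubility = 1.00 mM, k = 0.0614 min⁻¹)
    Q ⇌ G, rate k5*(csat - [G]) (kL = 0.0109 min⁻¹)
    J ⇌ Z (K = 0.690, k = 0.00871 min⁻¹)

At that time crystals E, counted in J, make 63.3 % of the 64.4 %. Reckoned at the toll over the remaining 25.4 h, this flask comes down to 32.8 %; it holds 34.7 % at 40.0 h. A neighbour flask charged with 0.040 M peaks at 37.8 %, which is 15.1 mM, a sum that lasts 12.1 h when reckoned at the toll; that neighbour holds 0 % J at 40.0 h.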